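Start from a leftover. If each product takes one reagent, the amber flask keeps about 65.3% of its reagent, yet waste outweighs either product. At 3.00 min amber already held 28.7% waste, more than the 22.6% of both products together.

| flask | left-handed substrate | right-handed substrate | reagent | remark | time |
|---|---|---|---|---|---|
| amber | 20 mM | 20 mM | 3 equiv (fed, over 10 min) | the very flask that is asked about, followed so far |  |
| red | 30 mM | 30 mM | 3 equiv (fed, over 10 min) | run made earlier |  |
| flask | 20 mM | 20 mM | 3.00 equiv (fed, over 10 min) |  | 50 min |

- amber (time / min: left-handed product / %, waste / %, right-handed product / %): 3.00: 14.0, 28.7, 8.6; 6.00: 24.8, 42.9, 18.8; 10.0: 31.3, 47.4, 21.2; 12.0: 29.2, 47.5, 21.6; 15.0: 31.0, 48.7, 22.0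
- red (time / min: left-handed product / %, waste / %, right-handed product / %): 4.00: 21.0, 33.5, 15.1; 8.00: 30.8, 45.6, 22.4; 15.0: 34.2, 43.5, 22.2; 25.0: 30.2, 43.9, 25.4; 50.0: 31.4, 43.6, 23.3

(scatter of a reading: 1 percentage point)

- the left-handed product standing at 50 min, as a percentage of the left-handed substrate and right-handed substrate together charged
- the waste standing at 50 min, as a percentage of the left-handed substrate and right-handed substrate together charged
- the right-handed product standing at 50 min, as a percentage of the left-handed substrate and right-handed substrate together charged

- reagent is single-handed; left-handed substrate and right-handed substrate are mirror images of each other, charged as a racemate, each of them at the stated concentration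
- the handed part of reagent does not stay in what it makes, so the products of the two hands are mirror images too

Amber's readings from 10.0 min on average 47.9% waste and 52.1% products. That gives 0.919 for D, the diversion ratio, which is plateau waste divided by both products together.

Turn the time first. By hand, nothing should move, because those averages add to >99.9% of the charge, which leaves little room for substrate still to react. The red run agrees: its waste reads 43.5% at 15.0 min and 43.6% at 50.0 min.

Turn the feed rate r next, meaning equivalents times substrate concentration over dosing time: 6.00 mM min⁻¹ in amber, 9.00 mM min⁻¹ in red. My reckoning freezes the feed rate. Suppose waste is a first-order loss of substrate that needs no reagent, while products follow the standing reagent, taken as a steady share of r times time (pseudo-first-order, with a rising constant). Substrate then lasts a time that goes as the inverse square root of r, and D goes with that time. For red this gives 0.750, and red reads 0.786. Red raised r through concentration, and amber and red both hold 3 equiv, so neither tests a change of equivalents.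

The asked flask has amber's recipe, so I keep D, and waste is D over one plus D, or 47.9%. The forecast, from the same readings, says 30.4%, 47.8% and 21.8%, holding that “amber's own plateau is the right basis”.

The flask gives 30.7%, 47.2% and 22.1%.

    reagent + left-handed substrate → left-handed product (k = 0.570 M⁻¹ s⁻¹)
    reagent + right-handed substrate → right-handed product (k = 0.310 M⁻¹ s⁻¹)
    left-handed substrate ⇌ achiral form (K = 0.800, k = 0.00720 s⁻¹)
    right-handed substrate ⇌ achiral form (K = 0.800, k = 0.00720 s⁻¹)
    achiral form → waste (k = 0.0120 s⁻¹)

The forecast is right, and waiting does not undo it. It would take 1.77 equiv or 5.55 equiv of reagent, the nearest amounts at which left-handed product has moved by 5 points. The flask's D is 0.894. At 12.0 equiv, the neighbour's D by the rule is 0.459, which means 31.5% waste; the computed neighbour holds 26.2%.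

(The data are simulated on assumed constants.)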